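**Retrosynthetic overview**

1. The strategy rests on the C3–C4 two-carbon bridge of the chroman. C3 carries ring B (bond C3–C1′) and C4 is bonded to ring A (bond C4–C4a), so both aryl–carbon bonds and the C3 stereocentre come from one vinyl unit in a three-component conjunctive coupling of ring B boronate 12, vinyllithium 20 and ring A triflate 18.
2. The C3–B bond left by that coupling marks the place of C2. One-carbon Matteson homologation with retention, oxidation and Mitsunobu closure of O1–C2 form the pyran ring (ring C) last; rings A and B are bought as arenes.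
3. Ring B comes from o-vanillin: benzylation and formate oxidation give a phenol with O3′ benzylated and O4′ free, which fixes the oxygen that is prenylated. Claisen rearrangement then places the 2-methylbut-3-en-2-yl group on C5′, and benzylation, C1′ bromination and borylation follow.
4. Ring A comes from 2,4-dihydroxybenzaldehyde (4-O-benzyl, 2-O-MOM, formate oxidation, triflation). Vinyllithium is made free of halide from Sn(CH=CH2)4, because lithium halide would shut down the cationic palladium pathway.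
5. The MOM group comes off before ring closure; the three benzyl ethers are cleaved at the end with BCl3/C6HMe5, which spares the terminal alkene and the methyl ether.

Key step: step 13

Remark (assumption): the (Rp,Rp) antipode of MandyPhos (C52H50FeN2P2) is taken to deliver the (S)-boronate 22; should its facial sense be the opposite, the (Sp,Sp) ligand is used and nothing else changes.

**Route**

Step 1
Reactants: 1 2-hydroxy-3-methoxybenzaldehyde (o-vanillin)
Product: 2 2-(benzyloxy)-3-methoxybenzaldehyde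
Conditions: BnBr, K2CO3, DMF, rt
Reagents that add atoms: benzyl bromide, BrCc1ccccc1
Why: Williamson etherification of the only phenol of 1, which the ortho-formyl group does not disturb under carbonate base.

Step 2
Reactants: 2 2-(benzyloxy)-3-methoxybenzaldehyde
Product: 4 2-(benzyloxy)-3-methoxyphenol, via aryl formate 3 (not isolated)
Conditions: mCPBA, CH2Cl2, 0 °C to rt; NaHCO3 wash; then K2CO3 (cat.), MeOH, rt
Reagents that add atoms: 3-chloroperoxybenzoic acid (mCPBA), OOC(=O)c1cccc(Cl)c1
Why: Baeyer–Villiger (Dakin-type) oxidation in which the electron-rich ortho-alkoxyaryl group migrates to give formate 3, cleaved by methanolysis to a phenol whose O3′ is benzylated and whose O4′ is free.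

Step 3
Reactants: 4 2-(benzyloxy)-3-methoxyphenol; 5 1-bromo-3-methylbut-2-ene (prenyl bromide)
Product: 6 2-(benzyloxy)-1-methoxy-3-[(3-methylbut-2-en-1-yl)oxy]benzene
Conditions: K2CO3, acetone, reflux
Reagents that add atoms: none
Why: Williamson O-alkylation (SN2 at the primary allylic bromide) under mild carbonate conditions, which favour O- over C-prenylation.

Step 4
Reactants: 6 2-(benzyloxy)-1-methoxy-3-[(3-methylbut-2-en-1-yl)oxy]benzene
Product: 8 2-(benzyloxy)-3-methoxy-6-(2-methylbut-3-en-2-yl)phenol, via ortho-dienone 7 (not isolated)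
Conditions: PhNEt2, 185 °C, sealed tube, Ar
Reagents that add atoms: none
Why: Aromatic Claisen rearrangement, a [3,3] shift that delivers the tertiary allyl terminus to the only free ortho position (C5′ of ring B), the other being blocked by the benzyloxy group, after which dienone 7 re-aromatises by tautomerisation.

Step 5
Reactants: 8 2-(benzyloxy)-3-methoxy-6-(2-methylbut-3-en-2-yl)phenol
Product: 9 2,3-bis(benzyloxy)-1-methoxy-4-(2-methylbut-3-en-2-yl)benzene
Conditions: BnBr, K2CO3, DMF, 60 °C
Reagents that add atoms: benzyl bromide, BrCc1ccccc1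
Why: Williamson benzylation of the hindered phenol, which also removes the free ortho-hydroxyl that could cyclise onto the allyl group in later electrophilic steps.

Step 6
Reactants: 9 2,3-bis(benzyloxy)-1-methoxy-4-(2-methylbut-3-en-2-yl)benzene
Product: 10 3,4-bis(benzyloxy)-1-bromo-2-methoxy-5-(2-methylbut-3-en-2-yl)benzene
Conditions: NBS, MeCN, 0 °C, dark
Reagents that add atoms: N-bromosuccinimide, O=C1CCC(=O)N1Br
Why: Electrophilic aromatic bromination at C1′, which is ortho to the methoxy group and para to the O4′ ether, whereas the other free position C6′ lies beside the quaternary carbon and the hindered monosubstituted alkene should react far more slowly than the trialkoxyarene.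

Step 7
Reactants: 10 3,4-bis(benzyloxy)-1-bromo-2-methoxy-5-(2-methylbut-3-en-2-yl)benzene
Product: 12 2-[3,4-bis(benzyloxy)-2-methoxy-5-(2-methylbut-3-en-2-yl)phenyl]-4,4,5,5-tetramethyl-1,3,2-dioxaborolane, via aryllithium 11 (not isolated)
Conditions: n-BuLi, THF, −78 °C; then i-PrOBpin, −78 °C to rt
Reagents that add atoms: n-butyllithium, [Li]CCCC (lithium of 11 only); 2-isopropoxy-4,4,5,5-tetramethyl-1,3,2-dioxaborolane, CC(C)OB1OC(C)(C)C(C)(C)O1
Why: Bromine–lithium exchange at −78 °C outpaces deprotonation at the benzylic ether positions, and aryllithium 11 is trapped by the borate ester (borylation) with loss of isopropoxide.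

Step 8
Reactants: 13 2,4-dihydroxybenzaldehyde
Product: 14 4-(benzyloxy)-2-hydroxybenzaldehyde
Conditions: BnBr, NaHCO3, KI (cat.), MeCN, 80 °C
Reagents that add atoms: benzyl bromide, BrCc1ccccc1
Why: Regioselective Williamson benzylation, since the 2-hydroxyl is tied up in a hydrogen bond to the formyl group and the weak base ionises only the more acidic 4-hydroxyl.

Step 9
Reactants: 14 4-(benzyloxy)-2-hydroxybenzaldehyde
Product: 15 4-(benzyloxy)-2-(methoxymethoxy)benzaldehyde
Conditions: MOMCl, i-Pr2NEt, CH2Cl2, 0 °C to rt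
Reagents that add atoms: chloromethyl methyl ether, COCCl
Why: O-alkylation of the chelated phenol with the reactive chloromethyl ether gives the MOM acetal, which is orthogonal to the benzyl ethers and stable to organolithium reagents.

Step 10
Reactants: 15 4-(benzyloxy)-2-(methoxymethoxy)benzaldehyde
Product: 17 4-(benzyloxy)-2-(methoxymethoxy)phenol, via aryl formate 16 (not isolated)
Conditions: mCPBA, CH2Cl2, 0 °C to rt; NaHCO3 wash; then K2CO3 (cat.), MeOH, rt
Reagents that add atoms: 3-chloroperoxybenzoic acid (mCPBA), OOC(=O)c1cccc(Cl)c1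
Why: Baeyer–Villiger (Dakin-type) oxidation in which ortho- and para-alkoxy groups make aryl migration strongly preferred, followed by methanolysis of formate 16 under conditions that leave the MOM acetal intact.

Step 11
Reactants: 17 4-(benzyloxy)-2-(methoxymethoxy)phenol
Product: 18 4-(benzyloxy)-2-(methoxymethoxy)phenyl trifluoromethanesulfonate
Conditions: PhNTf2, Et3N, DMAP (cat.), CH2Cl2, rt
Reagents that add atoms: N-phenylbis(trifluoromethanesulfonimide), O=S(=O)(N(c1ccccc1)S(=O)(=O)C(F)(F)F)C(F)(F)F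
Why: O-sulfonylation of the phenol with a mild triflating agent, which avoids strongly electrophilic Tf2O next to the acetal and gives a halide-free triflate.

Step 12
Reactants: 19 tetravinylstannane
Product: 20 vinyllithium
Conditions: n-BuLi (4 equiv), pentane, rt; filter, wash with pentane, dissolve in THF
Reagents that add atoms: n-butyllithium, [Li]CCCC
Why: Tin–lithium exchange (transmetallation) driven by precipitation of vinyllithium from pentane, which gives a reagent free of lithium halide as the cationic palladium pathway of step 13 requires.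

Step 13
Reactants: 12 2-[3,4-bis(benzyloxy)-2-methoxy-5-(2-methylbut-3-en-2-yl)phenyl]-4,4,5,5-tetramethyl-1,3,2-dioxaborolane; 20 vinyllithium; 18 4-(benzyloxy)-2-(methoxymethoxy)phenyl trifluoromethanesulfonate
Product: 22 (S)-2-{1-[3,4-bis(benzyloxy)-2-methoxy-5-(2-methylbut-3-en-2-yl)phenyl]-2-[4-(benzyloxy)-2-(methoxymethoxy)phenyl]ethyl}-4,4,5,5-tetramethyl-1,3,2-dioxaborolane, via vinyl boronate complex 21 (not isolated)
Conditions: 20, THF, 0 °C to rt; then Pd(OAc)2 (2 mol%), (Rp,Rp)-MandyPhos (1,1′-bis(diphenylphosphino)-2,2′-bis[α-(dimethylamino)benzyl]ferrocene, C52H50FeN2P2, 2.4 mol%), 18, THF, 60 °C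
Reagents that add atoms: none
Why: Vinyllithium adds to the boron of 12 to give the four-coordinate vinyl boronate 21; oxidative addition of 18 to zerovalent palladium (formed from Pd(OAc)2 and the diphosphine) gives a cationic aryl complex of divalent palladium that binds the vinyl group of 21 and triggers a 1,2-metallate shift, ring B moving from boron to the alpha carbon (C3–C1′) anti to palladium, and reductive elimination then joins ring A to the beta carbon (C4–C4a). The closest known reaction type is the palladium-catalysed enantioselective conjunctive cross-coupling of vinyl boron ate complexes bearing a migrating aryl group with aryl triflates. No ring closes in this step. The new stereocentre at C3 is set during the metallate shift by the ferrocenyl diphosphine, which decides the alkene face that palladium occupies. The step needs the shift to outrun direct Suzuki–Miyaura transfer of vinyl or aryl and Heck insertion into the spectator 2-methylbut-3-en-2-yl alkene: halide-free 20 and the triflate leaving group keep palladium cationic, the borate-bound alkene is far more electron-rich than the neopentyl-type terminal alkene, and the electron-rich ring B migrates readily.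

Step 14
Reactants: 22 (S)-2-{1-[3,4-bis(benzyloxy)-2-methoxy-5-(2-methylbut-3-en-2-yl)phenyl]-2-[4-(benzyloxy)-2-(methoxymethoxy)phenyl]ethyl}-4,4,5,5-tetramethyl-1,3,2-dioxaborolane
Product: 25 (S)-2-[3,4-bis(benzyloxy)-2-methoxy-5-(2-methylbut-3-en-2-yl)phenyl]-3-[4-(benzyloxy)-2-(methoxymethoxy)phenyl]propan-1-ol, via chloromethyl boronate complex 23 (not isolated), via homologated pinacol boronate 24 (not isolated)
Conditions: BrCH2Cl, n-BuLi, THF, −78 °C to rt; then NaOH (aq), H2O2, 0 °C to rt
Reagents that add atoms: bromochloromethane, ClCBr; n-butyllithium, [Li]CCCC (lithium of 23 only); hydrogen peroxide, OO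
Why: Matteson homologation, in which LiCH2Cl formed by bromine–lithium exchange in the presence of 22 adds to boron to give 23, the secondary alkyl group migrates to the CH2 carbon with loss of chloride and retention at C3, and alkaline H2O2 then oxidises the primary C–B bond of 24 to C–OH.

Step 15
Reactants: 25 (S)-2-[3,4-bis(benzyloxy)-2-methoxy-5-(2-methylbut-3-en-2-yl)phenyl]-3-[4-(benzyloxy)-2-(methoxymethoxy)phenyl]propan-1-ol
Product: 26 (S)-5-(benzyloxy)-2-{2-[3,4-bis(benzyloxy)-2-methoxy-5-(2-methylbut-3-en-2-yl)phenyl]-3-hydroxypropyl}phenol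
Conditions: TsOH·H2O (cat.), MeOH/THF, 40 °C
Reagents that add atoms: none
Why: Acid-catalysed acetal exchange with methanol removes the MOM group, while aryl benzyl ethers, the primary alcohol and the monosubstituted alkene are stable to catalytic acid at this temperature.

Step 16
Reactants: 26 (S)-5-(benzyloxy)-2-{2-[3,4-bis(benzyloxy)-2-methoxy-5-(2-methylbut-3-en-2-yl)phenyl]-3-hydroxypropyl}phenol
Product: 27 (S)-7-(benzyloxy)-3-[3,4-bis(benzyloxy)-2-methoxy-5-(2-methylbut-3-en-2-yl)phenyl]chromane
Conditions: PPh3, DIAD, THF, 0 °C to rt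
Reagents that add atoms: none
Why: Intramolecular Mitsunobu etherification in which the phenol displaces the activated primary oxyphosphonium group (6-exo-tet closure of O1–C2), C3 not being a reacting centre and so keeping its configuration.

Step 17
Reactants: 27 (S)-7-(benzyloxy)-3-[3,4-bis(benzyloxy)-2-methoxy-5-(2-methylbut-3-en-2-yl)phenyl]chromane
Product: 28 (S)-3-[3,4-dihydroxy-2-methoxy-5-(2-methylbut-3-en-2-yl)phenyl]chroman-7-ol (CNP0167796.2)
Conditions: BCl3, C6HMe5, CH2Cl2, −78 °C; MeOH quench at −78 °C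
Reagents that add atoms: none
Why: Lewis-acid debenzylation of aryl benzyl ethers, with pentamethylbenzene trapping the benzyl cation by Friedel–Crafts alkylation so that the electron-rich rings are not benzylated, at a temperature where the aryl methyl ether and the terminal alkene should be left alone.

**Compound list**

1 | 2-hydroxy-3-methoxybenzaldehyde (o-vanillin) | COc1cccc(C=O)c1O | starting material
2 | 2-(benzyloxy)-3-methoxybenzaldehyde | COc1cccc(C=O)c1OCc1ccccc1 | intermediate
3 | 2-(benzyloxy)-3-methoxyphenyl formate | COc1cccc(OC=O)c1OCc1ccccc1 | intermediate (not isolated)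
4 | 2-(benzyloxy)-3-methoxyphenol | COc1cccc(O)c1OCc1ccccc1 | intermediate
5 | 1-bromo-3-methylbut-2-ene (prenyl bromide) | CC(C)=CCBr | starting material
6 | 2-(benzyloxy)-1-methoxy-3-[(3-methylbut-2-en-1-yl)oxy]benzene | COc1cccc(OCC=C(C)C)c1OCc1ccccc1 | intermediate
7 | 2-(benzyloxy)-3-methoxy-6-(2-methylbut-3-en-2-yl)cyclohexa-2,4-dien-1-one (racemic at C6) | COC1=C(OCc2ccccc2)C(=O)C(C(C)(C)C=C)C=C1 | intermediate (not isolated)
8 | 2-(benzyloxy)-3-methoxy-6-(2-methylbut-3-en-2-yl)phenol | COc1ccc(C(C)(C)C=C)c(O)c1OCc1ccccc1 | intermediate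
9 | 2,3-bis(benzyloxy)-1-methoxy-4-(2-methylbut-3-en-2-yl)benzene | COc1ccc(C(C)(C)C=C)c(OCc2ccccc2)c1OCc1ccccc1 | intermediate
10 | 3,4-bis(benzyloxy)-1-bromo-2-methoxy-5-(2-methylbut-3-en-2-yl)benzene | COc1c(Br)cc(C(C)(C)C=C)c(OCc2ccccc2)c1OCc1ccccc1 | intermediate
11 | [3,4-bis(benzyloxy)-2-methoxy-5-(2-methylbut-3-en-2-yl)phenyl]lithium | COc1c([Li])cc(C(C)(C)C=C)c(OCc2ccccc2)c1OCc1ccccc1 | intermediate (not isolated)
12 | 2-[3,4-bis(benzyloxy)-2-methoxy-5-(2-methylbut-3-en-2-yl)phenyl]-4,4,5,5-tetramethyl-1,3,2-dioxaborolane | COc1c(OCc2ccccc2)c(OCc2ccccc2)c(C(C)(C)C=C)cc1B1OC(C)(C)C(C)(C)O1 | intermediate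
13 | 2,4-dihydroxybenzaldehyde | O=Cc1ccc(O)cc1O | starting material
14 | 4-(benzyloxy)-2-hydroxybenzaldehyde | O=Cc1ccc(OCc2ccccc2)cc1O | intermediate
15 | 4-(benzyloxy)-2-(methoxymethoxy)benzaldehyde | COCOc1cc(OCc2ccccc2)ccc1C=O | intermediate
16 | 4-(benzyloxy)-2-(methoxymethoxy)phenyl formate | COCOc1cc(OCc2ccccc2)ccc1OC=O | intermediate (not isolated)
17 | 4-(benzyloxy)-2-(methoxymethoxy)phenol | COCOc1cc(OCc2ccccc2)ccc1O | intermediate
18 | 4-(benzyloxy)-2-(methoxymethoxy)phenyl trifluoromethanesulfonate | COCOc1cc(OCc2ccccc2)ccc1OS(=O)(=O)C(F)(F)F | intermediate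
19 | tetravinylstannane | C=C[Sn](C=C)(C=C)C=C | starting material
20 | vinyllithium | [Li]C=C | intermediate
21 | lithium 2-[3,4-bis(benzyloxy)-2-methoxy-5-(2-methylbut-3-en-2-yl)phenyl]-2-ethenyl-4,4,5,5-tetramethyl-1,3,2-dioxaborolan-2-uide | [Li+].C=C[B-]1(c2cc(C(C)(C)C=C)c(OCc3ccccc3)c(OCc3ccccc3)c2OC)OC(C)(C)C(C)(C)O1 | intermediate (not isolated)
22 | (S)-2-{1-[3,4-bis(benzyloxy)-2-methoxy-5-(2-methylbut-3-en-2-yl)phenyl]-2-[4-(benzyloxy)-2-(methoxymethoxy)phenyl]ethyl}-4,4,5,5-tetramethyl-1,3,2-dioxaborolane | COc1c(OCc2ccccc2)c(OCc2ccccc2)c(C(C)(C)C=C)cc1[C@H](Cc1ccc(OCc2ccccc2)cc1OCOC)B1OC(C)(C)C(C)(C)O1 | intermediate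
23 | lithium 2-(chloromethyl)-2-{(S)-1-[3,4-bis(benzyloxy)-2-methoxy-5-(2-methylbut-3-en-2-yl)phenyl]-2-[4-(benzyloxy)-2-(methoxymethoxy)phenyl]ethyl}-4,4,5,5-tetramethyl-1,3,2-dioxaborolan-2-uide | COc1c(OCc2ccccc2)c(OCc2ccccc2)c(C(C)(C)C=C)cc1[C@H](Cc1ccc(OCc2ccccc2)cc1OCOC)[B-]1(CCl)OC(C)(C)C(C)(C)O1.[Li+] | intermediate (not isolated)
24 | (S)-2-{2-[3,4-bis(benzyloxy)-2-methoxy-5-(2-methylbut-3-en-2-yl)phenyl]-3-[4-(benzyloxy)-2-(methoxymethoxy)phenyl]propyl}-4,4,5,5-tetramethyl-1,3,2-dioxaborolane | COc1c(OCc2ccccc2)c(OCc2ccccc2)c(C(C)(C)C=C)cc1[C@H](Cc1ccc(OCc2ccccc2)cc1OCOC)CB1OC(C)(C)C(C)(C)O1 | intermediate (not isolated)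
25 | (S)-2-[3,4-bis(benzyloxy)-2-methoxy-5-(2-methylbut-3-en-2-yl)phenyl]-3-[4-(benzyloxy)-2-(methoxymethoxy)phenyl]propan-1-ol | COc1c(OCc2ccccc2)c(OCc2ccccc2)c(C(C)(C)C=C)cc1[C@H](Cc1ccc(OCc2ccccc2)cc1OCOC)CO | intermediate
26 | (S)-5-(benzyloxy)-2-{2-[3,4-bis(benzyloxy)-2-methoxy-5-(2-methylbut-3-en-2-yl)phenyl]-3-hydroxypropyl}phenol | COc1c(OCc2ccccc2)c(OCc2ccccc2)c(C(C)(C)C=C)cc1[C@H](Cc1ccc(OCc2ccccc2)cc1O)CO | intermediate
27 | (S)-7-(benzyloxy)-3-[3,4-bis(benzyloxy)-2-methoxy-5-(2-methylbut-3-en-2-yl)phenyl]chromane | C=CC(C)(C)c1cc([C@H]2COc3cc(OCc4ccccc4)ccc3C2)c(OC)c(OCc2ccccc2)c1OCc1ccccc1 | intermediate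
28 | (S)-3-[3,4-dihydroxy-2-methoxy-5-(2-methylbut-3-en-2-yl)phenyl]chroman-7-ol | C=CC(C)(C)c1cc([C@H]2COc3cc(O)ccc3C2)c(OC)c(O)c1O | target

**Step count**

Total: 17 steps. Longest linear sequence: 12 steps (steps 1–7, then 13–17).

**Steps most likely to fail**

Step 13 (conjunctive coupling). Oxidative addition of the electron-rich, ortho-substituted triflate may be slow, direct Suzuki–Miyaura transfer may compete with the metallate shift, and the ortho-methoxy group on the migrating ring may lower the facial selectivity. The fallback is an auxiliary-controlled alkylation that sets out from bromide 10 and aldehyde 15 and comes back at alcohol 25.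
- Bromide 10 is coupled with the zinc enolate BrZnCH2CO2Et under Pd2(dba)3/P(t-Bu)3 to give ethyl 2-[3,4-bis(benzyloxy)-2-methoxy-5-(2-methylbut-3-en-2-yl)phenyl]acetate F1.
- LiOH saponifies F1 to 2-[3,4-bis(benzyloxy)-2-methoxy-5-(2-methylbut-3-en-2-yl)phenyl]acetic acid F2.
- The pivaloyl mixed anhydride of F2 acylates (S)-4-benzyloxazolidin-2-one (Et3N, LiCl) to give (S)-4-benzyl-3-{2-[3,4-bis(benzyloxy)-2-methoxy-5-(2-methylbut-3-en-2-yl)phenyl]acetyl}oxazolidin-2-one F3.
- Aldehyde 15 is reduced with NaBH4 to [4-(benzyloxy)-2-(methoxymethoxy)phenyl]methanol F4, which neutral Appel conditions (CBr4, PPh3) convert into 4-(benzyloxy)-1-(bromomethyl)-2-(methoxymethoxy)benzene F5, used at once.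
- The sodium enolate of F3 (NaN(SiMe3)2, THF, −78 °C) is alkylated by F5 on the face away from the auxiliary benzyl group (Evans alkylation) to give (S)-4-benzyl-3-{(S)-2-[3,4-bis(benzyloxy)-2-methoxy-5-(2-methylbut-3-en-2-yl)phenyl]-3-[4-(benzyloxy)-2-(methoxymethoxy)phenyl]propanoyl}oxazolidin-2-one F6.
- LiBH4 removes the auxiliary reductively from F6 to give 25.

Step 4 (Claisen rearrangement). The ortho-allylphenol may reorganise further on heating (abnormal Claisen rearrangement, cyclisation onto the hydroxyl), and the allyl group may migrate to the para position through the blocked ortho site. The fallback is a cross-coupling that sets out from phenol 4 and comes back at 9.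
- Ortho-selective bromination of 4 (Br2, t-BuNH2, toluene, −78 °C) gives 2-(benzyloxy)-6-bromo-3-methoxyphenol F7.
- Benzylation (BnBr, K2CO3, DMF) gives 2,3-bis(benzyloxy)-1-bromo-4-methoxybenzene F8.
- A gamma-selective Suzuki–Miyaura coupling of F8 with 4,4,5,5-tetramethyl-2-(3-methylbut-2-en-1-yl)-1,3,2-dioxaborolane (Pd(OAc)2, a bulky biarylphosphine that favours the branched product, K3PO4, aqueous THF) installs the 2-methylbut-3-en-2-yl group and gives 9.

Step 17 (debenzylation). The Lewis acid may cleave the hindered methyl ether, or the freed O4′ hydroxyl may add across the neighbouring alkene under the acidic quench. The fallback replaces Lewis-acid ionisation by electron-transfer cleavage; it sets out from 27 and comes back at 28.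
- Lithium 4,4′-di-tert-butylbiphenylide (THF, −78 °C, MeOH quench) cleaves the three benzyl ethers reductively.
- The crude triphenol is acetylated (Ac2O, pyridine) and purified as (S)-3-[3,4-diacetoxy-2-methoxy-5-(2-methylbut-3-en-2-yl)phenyl]chroman-7-yl acetate F9.
- Methanolysis of F9 (K2CO3, degassed MeOH, 0 °C) gives 28.

**Further compounds**

F1 | step 13 | ethyl 2-[3,4-bis(benzyloxy)-2-methoxy-5-(2-methylbut-3-en-2-yl)phenyl]acetate | CCOC(=O)Cc1cc(C(C)(C)C=C)c(OCc2ccccc2)c(OCc2ccccc2)c1OC
F2 | step 13 | 2-[3,4-bis(benzyloxy)-2-methoxy-5-(2-methylbut-3-en-2-yl)phenyl]acetic acid | OC(=O)Cc1cc(C(C)(C)C=C)c(OCc2ccccc2)c(OCc2ccccc2)c1OC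
F3 | step 13 | (S)-4-benzyl-3-{2-[3,4-bis(benzyloxy)-2-methoxy-5-(2-methylbut-3-en-2-yl)phenyl]acetyl}oxazolidin-2-one | O=C(Cc1cc(C(C)(C)C=C)c(OCc2ccccc2)c(OCc2ccccc2)c1OC)N1[C@@H](Cc2ccccc2)COC1=O
F4 | step 13 | [4-(benzyloxy)-2-(methoxymethoxy)phenyl]methanol | OCc1ccc(OCc2ccccc2)cc1OCOC
F5 | step 13 | 4-(benzyloxy)-1-(bromomethyl)-2-(methoxymethoxy)benzene | BrCc1ccc(OCc2ccccc2)cc1OCOC
F6 | step 13 | (S)-4-benzyl-3-{(S)-2-[3,4-bis(benzyloxy)-2-methoxy-5-(2-methylbut-3-en-2-yl)phenyl]-3-[4-(benzyloxy)-2-(methoxymethoxy)phenyl]propanoyl}oxazolidin-2-one | O=C([C@@H](Cc1ccc(OCc2ccccc2)cc1OCOC)c1cc(C(C)(C)C=C)c(OCc2ccccc2)c(OCc2ccccc2)c1OC)N1[C@@H](Cc2ccccc2)COC1=O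
F7 | step 4 | 2-(benzyloxy)-6-bromo-3-methoxyphenol | COc1ccc(Br)c(O)c1OCc1ccccc1
F8 | step 4 | 2,3-bis(benzyloxy)-1-bromo-4-methoxybenzene | COc1ccc(Br)c(OCc2ccccc2)c1OCc1ccccc1
F9 | step 17 | (S)-3-[3,4-diacetoxy-2-methoxy-5-(2-methylbut-3-en-2-yl)phenyl]chroman-7-yl acetate | C=CC(C)(C)c1cc([C@H]2COc3cc(OC(C)=O)ccc3C2)c(OC)c(OC(C)=O)c1OC(C)=O
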